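Readings and results were computed on assumed constants.

Start from the late end of the ash flask, at 80 min, and climb down a ladder of paces read from the earlier runs.

in all of them: J 7.5 mM

| run | X | remark | time |
|---|---|---|---|
| ash | 0.30 M | the very flask that is asked about, followed so far |  |
| maple | 0.60 M | run made earlier |  |
| flask | 0.30 M |  | 80 min |

- ash (time / min: Z / %, X / %): 2.00: 0, 98.6; 4.00: 0, 95.8; 10.0: 0.2, 89.3; 25.0: 2.0, 74.9
- maple (time / min: Z / %, X / %): 6.00: 0.8, 94.0; 15.0: 1.4, 84.0; 30.0: 3.0, 70.9; 80.0: 9.1, 36.4

(each reading ± 0.5 percentage points)

- average number of monomer units in a chain (chains begun, living or dead) at 80 min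
- part of the X that has reacted at 80 min

- the average divides the monomer in chains by the number of chains begun, living and dead together
- the analysis behind the earlier runs scatters by 0.5 percentage points, standard deviation
- steps that have been proposed: Z -> Q; J -> E; X -> G; X + J -> D + Z; X + D -> Z + D
- the earlier runs do not show the number of chains; that part of a forecast is a guess

Take the loss of X first. Late in maple, X stands at 36.4%, which reads as a half-life of 54.9 min. Z is the next rung down: maple's 9.1% at 80.0 min is a pace of one full charge in 879 min, far slower than the loss of X. The selectivity, Z over reacted X, reads 14.3% in maple, so more X has gone than Z has come, presumably into G. Z -> Q shows no rung at all, since Z falls in no reading.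

Chains are not read. So set the zero of the scale at every J charged beginning a chain. For ash at 80 min, put Z at 4.55%, half maple's percent, the case where chains begin and grow in step with X. Z over J charged is then 1.82. Call this λ, the chain length per J charged. Maple's percent unchanged, the case where the charge cancels, gives 3.64. Divide λ by the part of J that has begun chains to get dp, so commit to dp above λ and leave that part open.

The forecast gives 5 for dp and 63% for c, noting “Chains begun cannot exceed 7.5 mM” before it guesses.

    Z → Q (k = 4.94 × 10⁻⁸ s⁻¹)
    J → E (k = 5.99 × 10⁻⁵ s⁻¹)
    X → G (k = 1.79 × 10⁻⁴ s⁻¹)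
    X + J → D + Z (k = 4.02 × 10⁻⁴ L mol⁻¹ s⁻¹)
    X + D → Z + D, rate k5*[D]*[X] (k = 0.0128 L mol⁻¹ s⁻¹)

The ash flask gives dp 7.65 and c 61.4%. At 80 min it holds Z 5.39% and D 0.00211 M, one D for each chain begun. Its λ is 2.15, above the low end 1.82, and λ over dp puts the part of J that began chains at 28.2%. A neighbour flask, like the ash flask but charged with 0.019 M of J, holds Z 12.7% at the same time, so its λ is 2.00. With its dp of 7.35, 27.3% of its J began chains.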